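**Assumption:** compounds 1, 2, 5, 7, 8, 10 and (R)-TRIP are taken as catalogue items, and (R)-TRIP is taken to deliver the allyl group to the Re face of the aldehyde, as in its standard allylborations (use (S)-TRIP if the observed sense is opposite).

## Retrosynthetic overview

1. Mycothiazole 13 ⇒ Suzuki disconnection inside the diene: (Z)-alkenylboronate 12 + 2-bromoalkene carbamate 11 (from acid 10 by Curtius).
2. 12 ⇒ aldehyde 6 + achiral gem-diboryl allyl reagent 9. One chiral-phosphoric-acid-catalysed allylboration forms the C–C bond, the only stereocentre and the Z-olefin.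
3. 6 ⇒ 2-chlorothiazole 4 + isobutyraldehyde 5 by direct α-heteroarylation, which creates the quaternary carbon (new step).
4. 4 ⇒ 2-chloro-4-(chloromethyl)thiazole 1 + pent-1-en-4-yne 2 (Cu sp–sp3 coupling, then Z-semihydrogenation).
5. Rings: the thiazole is bought intact; no ring is formed in the route.

## Route

**Step 1**
Reactants: 1, 2-chloro-4-(chloromethyl)-1,3-thiazole; 2, pent-1-en-4-yne
Product: 3, 2-chloro-4-(hex-5-en-2-yn-1-yl)-1,3-thiazole
Conditions: CuI (1.0 equiv), NaI (1.0 equiv), K2CO3 (1.5 equiv), DMF, rt, 16 h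
Reagents that add atoms: none beyond reactant 2 (pent-1-en-4-yne, C=CCC#C)
Why: Copper-acetylide SN2 alkylation (Cu-mediated sp–sp3 coupling) of the heterobenzylic chloride, activated in situ as the iodide; the C2–Cl bond is inert without Pd, and the mild carbonate base limits propargyl-to-allene isomerisation.

**Step 2**
Reactants: 3, 2-chloro-4-(hex-5-en-2-yn-1-yl)-1,3-thiazole
Product: 4, 2-chloro-4-[(2Z)-hexa-2,5-dien-1-yl]-1,3-thiazole
Conditions: H2 (1 atm), Lindlar catalyst, quinoline, EtOAc, 0 °C → rt, stopped at 1.0 equiv H2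
Reagents that add atoms: none (H2 adds only hydrogen)
Why: Lindlar syn-semihydrogenation gives the Z-alkene; the poisoned catalyst reduces the alkyne much faster than the terminal vinyl group and does not cleave the heteroaryl C–Cl bond.

**Step 3**
Reactants: 4, 2-chloro-4-[(2Z)-hexa-2,5-dien-1-yl]-1,3-thiazole; 5, isobutyraldehyde (3 equiv)
Product: 6, 2-{4-[(2Z)-hexa-2,5-dien-1-yl]-1,3-thiazol-2-yl}-2-methylpropanal
Conditions: [Pd(allyl)Cl]2 (2.5 mol%), dppf (6 mol%), Cs2CO3 (1.5 equiv), 1,4-dioxane, 80 °C, sealed tube, 12 h
Reagents that add atoms: none beyond reactant 5 (isobutyraldehyde, CC(C)C=O)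
Why: Proposed new method: direct Pd-catalysed α-heteroarylation of an α-branched aldehyde with a 2-chloro-1,3-thiazole to form the quaternary C–C(thiazol-2-yl) bond at the aldehyde oxidation level. Pd(0) inserts into the activated C2–Cl bond, the carbonate-generated enolate of isobutyraldehyde binds through carbon, and the wide-bite-angle dppf drives reductive elimination to the quaternary centre; the product has no α-hydrogen, so it cannot over-arylate or aldolise. The closest known reaction type is the Pd/bisphosphine/Cs2CO3 α-arylation of α-branched aldehydes with aryl bromides and chlorides, which to my knowledge has not been shown for 2-halo-1,3-azoles.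

**Step 4**
Reactants: 7, bis(4,4,5,5-tetramethyl-1,3,2-dioxaborolan-2-yl)methane; 8, vinyl bromide
Product: 9, 2,2'-(prop-2-ene-1,1-diyl)bis(4,4,5,5-tetramethyl-1,3,2-dioxaborolane) (achiral α-boryl allylboronate)
Conditions: LiTMP, THF, 0 °C; ZnBr2; then 8 (1 M in THF), Pd[P(t-Bu)3]2 (2 mol%), rt
Reagents that add atoms: none beyond reactant 8 (vinyl bromide, C=CBr)
Why: Deprotonation gives the doubly boron-stabilised carbanion, which is transmetalated to zinc and Negishi-coupled with the vinyl halide; this is a known route to allylic gem-diboronates.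

**Step 5**
Reactants: 10, 4-bromopent-4-enoic acid
Product: 11, methyl (3-bromobut-3-en-1-yl)carbamate
Conditions: DPPA, Et3N, toluene, rt → 85 °C; then MeOH, 70 °C
Reagents that add atoms: diphenylphosphoryl azide, [N-]=[N+]=NP(=O)(Oc1ccccc1)Oc1ccccc1 (supplies N); methanol, CO (supplies OCH3)
Why: Curtius rearrangement of the acyl azide to the isocyanate, trapped by methanol as the methyl carbamate; the vinyl bromide is untouched.

**Step 6**
Reactants: 6, 2-{4-[(2Z)-hexa-2,5-dien-1-yl]-1,3-thiazol-2-yl}-2-methylpropanal; 9, gem-diboryl allyl reagent (1.5 equiv)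
Product: 12, (3R,5Z)-2-{4-[(2Z)-hexa-2,5-dien-1-yl]-1,3-thiazol-2-yl}-2-methyl-6-(4,4,5,5-tetramethyl-1,3,2-dioxaborolan-2-yl)hex-5-en-3-ol. It may be isolated as, or equilibrate with, its cyclic 1,2-oxaborinin half-ester; either form is used directly in step 7.
Conditions: (R)-TRIP (10 mol%), 4 Å MS, toluene, −30 → 0 °C, 48 h
Reagents that add atoms: none beyond reactant 9 (C=CC(B1OC(C)(C)C(C)(C)O1)B1OC(C)(C)C(C)(C)O1)
Why: Chiral-phosphoric-acid-catalysed asymmetric allylboration through a closed chair transition state, with the acid hydrogen-bonded to a boronate oxygen and the formyl C–H. (R)-TRIP directs Re-face attack to give the (R)-carbinol. The α-boryl group sits pseudo-axial in the catalyst-bound chair, as is known for α-boryl allylboronates under this catalysis, so the new alkenylboronate is Z. The aldehyde is non-enolisable.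

**Step 7**
Reactants: 12, (R,Z)-alkenylboronate; 11, methyl (3-bromobut-3-en-1-yl)carbamate (1.2 equiv)
Product: 13, mycothiazole, methyl N-[(4Z,7R)-7-hydroxy-8-{4-[(2Z)-hexa-2,5-dien-1-yl]-1,3-thiazol-2-yl}-8-methyl-3-methylidenenon-4-en-1-yl]carbamate
Conditions: Pd(dppf)Cl2 (5 mol%), K3PO4 (3 equiv), THF/H2O (10:1), 45 °C
Reagents that add atoms: none beyond reactant 11 (C=C(Br)CCNC(=O)OC)
Why: Suzuki–Miyaura alkenyl–alkenyl coupling proceeds with retention of the Z-boronate geometry and tolerates the free OH, the carbamate NH and the skipped diene; the carbinol centre is not epimerisable under these conditions.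

## Compound list

1 | 2-chloro-4-(chloromethyl)-1,3-thiazole | ClCc1csc(Cl)n1 | starting material
2 | pent-1-en-4-yne | C=CCC#C | starting material
3 | 2-chloro-4-(hex-5-en-2-yn-1-yl)-1,3-thiazole | C=CCC#CCc1csc(Cl)n1 | intermediate
4 | 2-chloro-4-[(2Z)-hexa-2,5-dien-1-yl]-1,3-thiazole | C=CC/C=C\Cc1csc(Cl)n1 | intermediate
5 | isobutyraldehyde | CC(C)C=O | starting material
6 | 2-{4-[(2Z)-hexa-2,5-dien-1-yl]-1,3-thiazol-2-yl}-2-methylpropanal | C=CC/C=C\Cc1csc(C(C)(C)C=O)n1 | intermediate
7 | bis(pinacolatoboryl)methane | C(B1OC(C)(C)C(C)(C)O1)B1OC(C)(C)C(C)(C)O1 | starting material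
8 | vinyl bromide | C=CBr | starting material
9 | 2,2'-(prop-2-ene-1,1-diyl)bis(4,4,5,5-tetramethyl-1,3,2-dioxaborolane) | C=CC(B1OC(C)(C)C(C)(C)O1)B1OC(C)(C)C(C)(C)O1 | intermediate
10 | 4-bromopent-4-enoic acid | C=C(Br)CCC(=O)O | starting material
11 | methyl (3-bromobut-3-en-1-yl)carbamate | C=C(Br)CCNC(=O)OC | intermediate
12 | (3R,5Z)-2-{4-[(2Z)-hexa-2,5-dien-1-yl]thiazol-2-yl}-2-methyl-6-(pinacolatoboryl)hex-5-en-3-ol | C=CC/C=C\Cc1csc(C(C)(C)[C@H](O)C/C=C\B2OC(C)(C)C(C)(C)O2)n1 | intermediate
13 | mycothiazole | C=CC/C=C\Cc1csc(C(C)(C)[C@H](O)C/C=C\C(=C)CCNC(=O)OC)n1 | target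

## Summary

Total steps: 7. Longest linear sequence: 5 (steps 1, 2, 3, 6, 7).

Steps most likely to fail:

1. **Step 3 (proposed new α-heteroarylation).** Risks are slow coupling at the thiazol-2-yl chloride, Pd–H isomerisation of the skipped diene, and base-induced deformylation of the product. Fallback with known chemistry: build the quaternary carbon into the ring by Hantzsch synthesis. Thionate ethyl 2-cyano-2-methylpropanoate (NaSH/MgCl2), condense with 1,3-dichloroacetone to give ethyl 2-[4-(chloromethyl)thiazol-2-yl]-2-methylpropanoate, apply the step 1–2 chemistry to the chloromethyl group, then reduce with DIBAL-H at −78 °C to 6 (two extra steps).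
2. **Step 6 (asymmetric allylboration).** The aldehyde is α-quaternary and carries a Lewis-basic thiazole, so rate, ee or Z/E ratio may suffer. Fallback: change the C3 linchpin from allyl to propargyl. Run the same acid-catalysed addition with allenyl-Bpin to give the homopropargylic alcohol, Sonogashira-couple with 11, and reduce the conjugated enyne Z-selectively with Zn(Cu/Ag) (one extra step, no olefin-geometry issue in the C–C bond-forming step).
3. **Step 2 (Lindlar semihydrogenation).** The thiazole sulfur may poison the catalyst, and the terminal vinyl group may over-reduce. Fallback: avoid alkyne reduction by forming the Z-olefin before coupling. Z-selective (trans) hydroboration of 2 gives (Z)-penta-1,4-dienyl-Bpin, which is joined to chloride 1 by an sp3–sp2 Suzuki coupling.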